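All runs were computed for an exercise, noise included.

**The question.** Which of elm, birch and ash ends highest in D? Solid E dissolves to G. G may turn into D on the catalyst Z, or into L without it, and Z may decay to X.

common to all: E 10 mM
- summer: Z 0.01 mol%; temperature 14 °C; run made earlier
- noon: Z 0.04 mol%; temperature 31 °C; run made earlier
- elm: Z 0.02 mol%; at 37 °C until 4.0 min, from then on at 7 °C; time 5.0 min
- birch: Z 0.02 mol%; temperature 7 °C; time 5.0 min
- ash: Z 0.02 mol%; temperature 37 °C; time 5.0 min

- summer (time / min: D / %): 0.667: 6.3; 1.33: 14.5; 2.00: 27.1; 2.50: 36.8; 3.00: 47.8; 4.00: 65.6
- noon (time / s: D / %): 10.0: 1.3; 15.0: 4.1; 25.0: 6.5; 50.0: 21.3; 80.0: 39.0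

(scatter of a reading: 1 percentage point)

- given per volume of solution although it is solid: E
- steps thought possible: Z -> X; G + Z -> D + Z; G -> L; E <-> G
- at the start none of E is in solution
- what has only dissolved of E counts as not reacted

- the flask that comes out highest in amount of D, in percent of the E charged, or "all alike" when all lie within 1.5 percentage points (elm / birch / ash / all alike)
- D at the end, in percent of the E charged, elm
- D at the end, in percent of the E charged, birch
- D at the end, in percent of the E charged, ash

**Fastest rung.** Lines through the late readings cut the time axis at 13.9 s in the noon run and 0.592 min in the summer run. I took these lags as the time G needs to build up.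

**Middle rung.** At its late pace of D, the noon run needs 2.82 min for the whole charge. I called this the draw time: the charge of E divided by the late rate of D. The summer run gives 5.19 min. So 4.00 times the Z, in a warmer flask, shortened it by a factor of 1.84. I read that as a ceiling from the dissolving of E.

**Slowest rung.** For ash I took the noon draw time. It ends before elm's change of temperature at 4.0 min, so I expected elm to match ash. The end of each flask then depends on the split of G between D and L, its selectivity. The runs show D alone, so I could only guess that split. My guess was that cold birch loses less G to L and ends highest, if its draw time fits inside 5.0 min.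

**The result.** The forecast, unlike my guess, put ash first, with 85% in elm, 82% in birch and 86% in ash, holding that “dissolution of E largely limits the rate”. The flasks gave 83.0% in elm, 98.0% in birch and 83.0% in ash, so birch came highest.

    Z → X (k = 2.50 × 10⁻⁴ /s, Ea = 271 kJ/mol)
    G + Z → D + Z, rate k2*[G]*[Z]/(1 + ([G]/Km2) + ([G]/Ksi2)^2) (3.70 mM, 6.70 mM, k = 27000 /M/s, Ea = 9.00 kJ/mol)
    G → L (k = 0.00830 /s, Ea = 79.0 kJ/mol)
    E ⇌ G, rate k4*(cs4 - [G]) while solid is left; crystals form when [G] > cs4 (solubility = 9.80 mM, k = 0.00640 /s)
    (constants at 37 °C)

**The split.** In ash, E stood at 15.5% after 2.50 min, a mean pace of one charge in 2.96 min, against the draw time of 2.82 min from noon. At the end E stood at 0% in birch and 0% in ash. The turning of G into L is the main reason for what birch lacks: struck out, it lifts birch from 98.0% to 99.2%. What temperature does to that step is part of the reason for the gap: without it, ash minus birch moves from −15 percentage points to 1.1 points. The neighbour is ash repeated at 12 °C. Its 0.02 mol% of Z lies between the summer and noon loadings, so I took the geometric mean of their draw times, 3.83 min, which fits inside 5.0 min. That flask ended with D 97.5%, L 2.06%, and 0.41% of the charged E still there, solid or dissolved.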